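At 80 min I read how much substrate stands as double product, crystals counted.

substrate 0.25 M; reagent 4.00 equiv; time 80 min

1. the double product and crystals together standing at 80 min, as a percentage of the substrate charged
2. the change that raises the amount of double product and crystals together at 80 min, in percent of the substrate charged most ("none" if none brings more than 2 percentage points) (Tuesday's / Saturday's / Thursday's / none)
3. amount of double product and crystals together at 80 min, in percent of the substrate charged, after Thursday's

- double product is meant together with its crystals
- solid, in amounts per volume of the solution: crystals
- run time (flask): 80 min

- Tuesday's: doubling the amount of reagent, all else as stated
- Saturday's: doubling the solubility in step 1, all else as stated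
- Thursday's: doubling the dissolution coefficient of step 1, all else as stated

    crystals ⇌ double product, rate k1*(cs1 - [double product]) while solid is left; crystals form when [double product] > cs1 (cs1 = 2.5 mM, k1 = 0.0020 /s)
    substrate + reagent → mono adduct (k2 = 0.0039 /M/s)
    reagent + double product → tris adduct (k3 = 0.0028 /M/s)
    reagent + mono adduct → double product (k4 = 0.0013 /M/s)

Reagent turns substrate into mono adduct, mono adduct into double product, and dissolved double product into tris adduct. Crystals shelter double product, and I assume they grow with the dissolution coefficient. So I turn constants into times. At the charged [reagent] of 1.00 M, attack on dissolved double product has a pseudo-first-order time of 5.95 min. Entry into crystals takes 8.33 min, longer than attack, but not by much. At the charge this gives 41.7%, and that fraction, the chance that dissolved double product reaches the crystals before reagent reaches it, is my capture share.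

Is y then 41.7%? No, [reagent] falls. Reaching double product costs two equivalents, which leaves 0.500 M before attack takes its part, and there the share is 58.8%. Midway I take 50.2%.

But has the mono adduct gone through by then? At 0.500 M it keeps about 4.42% unconverted, so y comes to 48.0%.

And the solubility? Entry into crystals runs on [double product] minus 2.5 mM, not on [double product] itself. My share does not hold this, so where [double product] stands near 2.5 mM it counts too much entry, and I leave that uncorrected.

The same reckoning serves the changes. Thursday's gives 63.5%. Tuesday's gives about 29.3%, with mono adduct ignored. Saturday's doubles 2.5 mM, which lowers entry into crystals at a given [double product], so I expect no gain from it. So I commit to Thursday's, the highest.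

The forecast says 49%, Thursday's and 61.5% after Thursday's, holding that “crystallisation rate limits protection from over-addition”.

The simulation gives 49.5%, with Thursday's best at 13 percentage points, and 62.3% after it.

With 40.3% of reagent remaining at 80.0 min, this flask has a capture share of 63.9%. It then holds 49.5% double product and 44.7% tris adduct, a split of 52.5%, above the capture share at the charge and below the one at that reading. The neighbouring flask with 10.0 equiv of reagent has a capture share of 22.2% at its charge, and at 80.0 min its double product stands at 19.5%.

The rate constants were drawn at random within sensible limits.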